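**Retrosynthetic overview**

1. The target is traced back, through global hydrolysis, to its methyl ester / aryl silyl ether, and this 2H-chromene to an (S)-2,2-disubstituted chroman-4-one; the C4 oxygen is a temporary activating group that leaves as water (reduction, dehydration).
2. The chromanone is cut at the exocyclic bond between C2 of the pyran ring and C9 of the side chain. This gives a flat 6-silyloxy-2,7,8-trimethylchromone and a C18 diene ester, joined by hydrozirconation of the diene and copper-catalysed enantioselective dearomative alkylation of the chromone-derived benzopyrylium ion.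
3. Enabling feature: C2 lies between ring oxygen O1 and C3 of a 2H-pyran ring fused to the benzene ring. With oxygen at C4 this ring is a chromone, whose O-silylated form is an aromatic 4-silyloxy-1-benzopyrylium cation with C2 as its only conjugate-acceptor carbon; attack there creates the quaternary stereocentre and leaves C3–C4 ready to become the alkene.
4. The chromone comes from 2,3-dimethylhydroquinone (acylation, Claisen condensation/cyclodehydration, silylation). The diene ester comes from geranyl acetate (cleavage of the terminal alkene) and a homoprenylated Still–Gennari phosphonate (Z-enoate), then acetate to enal to terminal diene.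
5. Ring order: the benzene ring is bought; the pyranone ring is closed in step 2, dearomatised in step 11, and receives its C3=C4 alkene in step 13.

Key step: step 11

Assumption: the sense of induction of the copper–phosphoramidite catalyst on this cation cannot be predicted with certainty; the ligand antipode that gives the (S) configuration at C2 is to be chosen in a model run, and the route is written for that antipode.

**Route**

Step 1
Reactants: 1 2,3-dimethylhydroquinone
Product: 2 1-(2,5-dihydroxy-3,4-dimethylphenyl)ethan-1-one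
Conditions: AcOH, BF3·OEt2, 110 °C
Reagents that add atoms: acetic acid, CC(=O)O
Why: Lewis-acid-mediated Friedel–Crafts/Fries C-acylation ortho to a hydroxyl group should give one product, because the two free ring positions are equivalent and the first acyl group deactivates the ring towards a second.

Step 2
Reactants: 2 1-(2,5-dihydroxy-3,4-dimethylphenyl)ethan-1-one
Product: 4 6-hydroxy-2,7,8-trimethyl-4H-chromen-4-one, via diketone 3 (not isolated)
Conditions: NaH (excess), EtOAc, THF, reflux; then conc. HCl, AcOH, 90 °C
Reagents that add atoms: ethyl acetate, CCOC(C)=O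
Why: Claisen condensation of the ketone enolate with ethyl acetate should give the 1,3-diketone, whose ortho-hydroxyl adds to the distal carbonyl and loses water under acid to close the pyranone ring (classical 2-methylchromone synthesis).

Step 3
Reactants: 4 6-hydroxy-2,7,8-trimethyl-4H-chromen-4-one
Product: 5 6-(tert-butyldimethylsilyloxy)-2,7,8-trimethyl-4H-chromen-4-one
Conditions: TBSCl, imidazole, DMF, rt
Reagents that add atoms: tert-butyldimethylsilyl chloride, CC(C)(C)[Si](C)(C)Cl
Why: Standard silylation of the only hydroxyl group gives an aryl silyl ether that tolerates silyl triflate, borohydride and the dehydration, and falls off in the final hydroxide step.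

Step 4
Reactants: 6 geranyl acetate
Product: 7 (2E)-5-(3,3-dimethyloxiran-2-yl)-3-methylpent-2-en-1-yl acetate (racemic)
Conditions: mCPBA (1.0 equiv), CH2Cl2, 0 °C
Reagents that add atoms: 3-chloroperbenzoic acid, OOC(=O)c1cccc(Cl)c1
Why: Prilezhaev epoxidation should take the electron-rich terminal trisubstituted alkene in preference to the 2,3-alkene, which is deactivated by the allylic acetate; the racemic epoxide stereocentre is destroyed in the next step.

Step 5
Reactants: 7 (2E)-5-(3,3-dimethyloxiran-2-yl)-3-methylpent-2-en-1-yl acetate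
Product: 9 (2E)-3-methyl-6-oxohex-2-en-1-yl acetate, via diol 8 (not isolated)
Conditions: H5IO6, THF/H2O, 0 °C to rt
Reagents that add atoms: none
Why: Periodic acid hydrolyses the epoxide (water opening at the tertiary carbon, so the aldehyde oxygen is the former epoxide oxygen) and cleaves the resulting glycol (Malaprade cleavage) to the aldehyde and acetone without touching the E-alkene or the acetate.

Step 6
Reactants: 10 methyl 2-[bis(2,2,2-trifluoroethoxy)phosphoryl]acetate; 11 5-bromo-2-methylpent-2-ene
Product: 12 methyl 2-[bis(2,2,2-trifluoroethoxy)phosphoryl]-6-methylhept-5-enoate (racemic)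
Conditions: NaH, DMF, 0 °C; then 11, NaI (cat.), rt to 50 °C
Reagents that add atoms: none
Why: SN2 C-alkylation of the sodium phosphonoacetate by the primary homoallylic halide (iodide-assisted) should give the mono-alkylated phosphonate, the non-nucleophilic base sparing the trifluoroethyl esters on phosphorus.

Step 7
Reactants: 12 methyl 2-[bis(2,2,2-trifluoroethoxy)phosphoryl]-6-methylhept-5-enoate; 9 (2E)-3-methyl-6-oxohex-2-en-1-yl acetate
Product: 13 methyl (2Z,6E)-8-acetoxy-6-methyl-2-(4-methylpent-3-en-1-yl)octa-2,6-dienoate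
Conditions: KN(SiMe3)2, 18-crown-6, THF, −78 °C
Reagents that add atoms: none
Why: Still–Gennari variant of the Horner–Wadsworth–Emmons reaction, in which the electron-poor phosphonate under dissociating conditions eliminates rapidly from the kinetic adduct, should place the ester and the aldehyde-derived chain cis (Z) on the new trisubstituted alkene.

Step 8
Reactants: 13 methyl (2Z,6E)-8-acetoxy-6-methyl-2-(4-methylpent-3-en-1-yl)octa-2,6-dienoate
Product: 14 methyl (2Z,6E)-8-hydroxy-6-methyl-2-(4-methylpent-3-en-1-yl)octa-2,6-dienoate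
Conditions: K2CO3 (cat.), MeOH, 0 °C
Reagents that add atoms: none
Why: Base-catalysed methanolysis removes the acetate, while the hindered conjugated methyl ester is degenerate towards methanol and should be unchanged.

Step 9
Reactants: 14 methyl (2Z,6E)-8-hydroxy-6-methyl-2-(4-methylpent-3-en-1-yl)octa-2,6-dienoate
Product: 15 methyl (2Z,6E)-6-methyl-2-(4-methylpent-3-en-1-yl)-8-oxoocta-2,6-dienoate
Conditions: Dess–Martin periodinane, CH2Cl2, 0 °C to rt
Reagents that add atoms: none
Why: Dess–Martin oxidation of the primary allylic alcohol should give the E-enal without over-oxidation or alkene isomerisation.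

Step 10
Reactants: 15 methyl (2Z,6E)-6-methyl-2-(4-methylpent-3-en-1-yl)-8-oxoocta-2,6-dienoate
Product: 16 methyl (2Z,6E)-6-methyl-2-(4-methylpent-3-en-1-yl)nona-2,6,8-trienoate
Conditions: Ph3PCH3Br, KN(SiMe3)2, THF, 0 °C; then 15, −78 to 0 °C
Reagents that add atoms: methyltriphenylphosphonium bromide, C[P+](c1ccccc1)(c1ccccc1)c1ccccc1.[Br-]
Why: Wittig methylenation of the enal with the non-stabilised ylide should give the terminal 1,3-diene (as for geranial), the hindered conjugated ester being inert at low temperature and the existing alkene geometries untouched.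

Step 11
Reactants: 16 methyl (2Z,6E)-6-methyl-2-(4-methylpent-3-en-1-yl)nona-2,6,8-trienoate; 5 6-(tert-butyldimethylsilyloxy)-2,7,8-trimethyl-4H-chromen-4-one
Product: 20 methyl (2Z,6E)-9-[(2S)-6-(tert-butyldimethylsilyloxy)-2,7,8-trimethyl-4-oxochroman-2-yl]-6-methyl-2-(4-methylpent-3-en-1-yl)nona-2,6-dienoate, via alkylzirconocene chloride 17 (not isolated), via silyloxybenzopyrylium triflate 18 (not isolated), via trimethylsilyl enol ether 19 (not isolated)
Conditions: 16 (1.4 equiv), Cp2Zr(H)Cl (1.3 equiv), CH2Cl2, rt; separately 5, TMSOTf (1.05 equiv), CH2Cl2, 0 °C; combine over CuCl (10 mol %), AgNTf2 (11 mol %), chiral BINOL-derived bis(1-phenylethyl)amine phosphoramidite (12 mol %), Et2O, 0 °C to rt; then 1 M HCl, THF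
Reagents that add atoms: none
Why: Proposed new method: Cp2Zr(H)Cl adds across the only monosubstituted C=C of 16 (1,2-hydrozirconation of the terminal vinyl group of the 1,3-diene, zirconium at the terminal carbon) to give the homoallylic alkylzirconocene 17, while TMSOTf O-silylates chromone 5 to the aromatic 4-silyloxy-1-benzopyrylium triflate 18; zirconium-to-copper transmetalation gives a ligand-bound alkylcopper (monovalent copper) that π-binds the C2=C3 bond of 18, adds at C2 through a trivalent copper intermediate and reductively eliminates, forming the C2–C9 bond and enol silane 19, which aqueous acid converts to ketone 20. The closest known reaction types are the copper–phosphoramidite-catalysed asymmetric conjugate addition of alkene-derived alkylzirconocenes to β-methyl cyclic enones with a silyl halide additive (quaternary centres) and the copper-catalysed enantioselective alkynylation of 2-alkyl-4-silyloxybenzopyrylium triflates to tetrasubstituted C2 ethers; new is the transfer of an sp3 alkyl group to such a cation. No ring is closed: the flat pyrylium ring is dearomatised and its C2 becomes the only stereocentre of the target. That centre is set by catalyst control, the chiral phosphoramidite on copper distinguishing the enantiotopic faces of the cation through the difference between the C2 methyl group and the ring oxygen. Site selectivity is secured by the C4 silyloxy group, which leaves C2 as the only conjugate-acceptor carbon, and the alkylzirconocene is neither basic enough to deprotonate the acidic C2 methyl group nor nucleophilic enough to add without copper, so a racemic background reaction should be negligible. Chemoselectivity of the hydrozirconation rests on the much higher rate at the terminal vinyl group and on keeping the diene in slight excess over Cp2Zr(H)Cl, so that no Zr–H remains for the slower reduction of the methyl ester or of the cation.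

Step 12
Reactants: 20 methyl (2Z,6E)-9-[(2S)-6-(tert-butyldimethylsilyloxy)-2,7,8-trimethyl-4-oxochroman-2-yl]-6-methyl-2-(4-methylpent-3-en-1-yl)nona-2,6-dienoate
Product: 21 methyl (2Z,6E)-9-[(2S)-6-(tert-butyldimethylsilyloxy)-4-hydroxy-2,7,8-trimethylchroman-2-yl]-6-methyl-2-(4-methylpent-3-en-1-yl)nona-2,6-dienoate (mixture of C4 epimers)
Conditions: NaBH4, MeOH/THF, −10 °C
Reagents that add atoms: none
Why: Borohydride 1,2-reduction of the aryl ketone at low temperature should outrun retro-oxa-Michael opening (which would racemise C2) and leave the conjugated ester alone; the new C4 centre is uncontrolled and irrelevant because it is removed in the next step.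

Step 13
Reactants: 21 methyl (2Z,6E)-9-[(2S)-6-(tert-butyldimethylsilyloxy)-4-hydroxy-2,7,8-trimethylchroman-2-yl]-6-methyl-2-(4-methylpent-3-en-1-yl)nona-2,6-dienoate
Product: 22 methyl (2Z,6E)-9-[(2S)-6-(tert-butyldimethylsilyloxy)-2,7,8-trimethyl-2H-chromen-2-yl]-6-methyl-2-(4-methylpent-3-en-1-yl)nona-2,6-dienoate
Conditions: Burgess reagent, toluene, 50 °C
Reagents that add atoms: none
Why: Burgess dehydration of the secondary benzylic alcohol through its sulfamate ester under non-acidic conditions should give the conjugated C3=C4 alkene (only C3 carries β-hydrogens) without a long-lived C4 cation that the side-chain alkenes could trap.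

Step 14
Reactants: 22 methyl (2Z,6E)-9-[(2S)-6-(tert-butyldimethylsilyloxy)-2,7,8-trimethyl-2H-chromen-2-yl]-6-methyl-2-(4-methylpent-3-en-1-yl)nona-2,6-dienoate
Product: 23 (2Z,6E)-9-[(2S)-6-hydroxy-2,7,8-trimethyl-2H-chromen-2-yl]-6-methyl-2-(4-methylpent-3-en-1-yl)nona-2,6-dienoic acid (CNP0158414.2)
Conditions: LiOH, THF/MeOH/H2O (degassed), 40 °C, dark; then 1 M HCl to pH 3, 0 °C
Reagents that add atoms: lithium hydroxide, [Li+].[OH-]
Why: Hydroxide should saponify the methyl ester and cleave the aryl silyl ether in one operation; the quaternary C2 cannot epimerise under base, and exclusion of oxygen and light guards the electron-rich chromenol against oxidation and against photochemical ring opening that would racemise C2.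

**Compound list**

1 | 2,3-dimethylhydroquinone (2,3-dimethylbenzene-1,4-diol) | Cc1c(C)c(O)ccc1O | starting material
2 | 1-(2,5-dihydroxy-3,4-dimethylphenyl)ethan-1-one | CC(=O)c1cc(O)c(C)c(C)c1O | intermediate
3 | 1-(2,5-dihydroxy-3,4-dimethylphenyl)butane-1,3-dione | CC(=O)CC(=O)c1cc(O)c(C)c(C)c1O | intermediate (not isolated)
4 | 6-hydroxy-2,7,8-trimethyl-4H-chromen-4-one | Cc1cc(=O)c2cc(O)c(C)c(C)c2o1 | intermediate
5 | 6-(tert-butyldimethylsilyloxy)-2,7,8-trimethyl-4H-chromen-4-one | Cc1cc(=O)c2cc(O[Si](C)(C)C(C)(C)C)c(C)c(C)c2o1 | intermediate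
6 | geranyl acetate, (2E)-3,7-dimethylocta-2,6-dien-1-yl acetate | CC(C)=CCC/C(C)=C/COC(C)=O | starting material
7 | (2E)-5-(3,3-dimethyloxiran-2-yl)-3-methylpent-2-en-1-yl acetate (racemic) | CC1(C)OC1CC/C(C)=C/COC(C)=O | intermediate
8 | (2E)-6,7-dihydroxy-3,7-dimethyloct-2-en-1-yl acetate (racemic) | CC(C)(O)C(O)CC/C(C)=C/COC(C)=O | intermediate (not isolated)
9 | (2E)-3-methyl-6-oxohex-2-en-1-yl acetate | O=CCC/C(C)=C/COC(C)=O | intermediate
10 | methyl 2-[bis(2,2,2-trifluoroethoxy)phosphoryl]acetate | COC(=O)CP(=O)(OCC(F)(F)F)OCC(F)(F)F | starting material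
11 | 5-bromo-2-methylpent-2-ene | CC(C)=CCCBr | starting material
12 | methyl 2-[bis(2,2,2-trifluoroethoxy)phosphoryl]-6-methylhept-5-enoate (racemic) | COC(=O)C(CCC=C(C)C)P(=O)(OCC(F)(F)F)OCC(F)(F)F | intermediate
13 | methyl (2Z,6E)-8-acetoxy-6-methyl-2-(4-methylpent-3-en-1-yl)octa-2,6-dienoate | CC(C)=CCC/C(=C/CC/C(C)=C/COC(C)=O)C(=O)OC | intermediate
14 | methyl (2Z,6E)-8-hydroxy-6-methyl-2-(4-methylpent-3-en-1-yl)octa-2,6-dienoate | CC(C)=CCC/C(=C/CC/C(C)=C/CO)C(=O)OC | intermediate
15 | methyl (2Z,6E)-6-methyl-2-(4-methylpent-3-en-1-yl)-8-oxoocta-2,6-dienoate | CC(C)=CCC/C(=C/CC/C(C)=C/C=O)C(=O)OC | intermediate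
16 | methyl (2Z,6E)-6-methyl-2-(4-methylpent-3-en-1-yl)nona-2,6,8-trienoate | CC(C)=CCC/C(=C/CC/C(C)=C/C=C)C(=O)OC | intermediate
17 | chlorobis(cyclopentadienyl)[(3E,7Z)-8-(methoxycarbonyl)-4,12-dimethyltrideca-3,7,11-trien-1-yl]zirconium | CC(C)=CCC/C(=C/CC/C(C)=C/CC[Zr](Cl)(C1C=CC=C1)C1C=CC=C1)C(=O)OC | intermediate (not isolated)
18 | 6-(tert-butyldimethylsilyloxy)-2,7,8-trimethyl-4-(trimethylsilyloxy)chromenylium trifluoromethanesulfonate | Cc1cc(O[Si](C)(C)C)c2cc(O[Si](C)(C)C(C)(C)C)c(C)c(C)c2[o+]1.[O-]S(=O)(=O)C(F)(F)F | intermediate (not isolated)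
19 | methyl (2Z,6E)-9-[(2S)-6-(tert-butyldimethylsilyloxy)-2,7,8-trimethyl-4-(trimethylsilyloxy)-2H-chromen-2-yl]-6-methyl-2-(4-methylpent-3-en-1-yl)nona-2,6-dienoate | CC(C)=CCC/C(=C/CC/C(C)=C/CC[C@@]1(C)C=C(O[Si](C)(C)C)c2cc(O[Si](C)(C)C(C)(C)C)c(C)c(C)c2O1)C(=O)OC | intermediate (not isolated)
20 | methyl (2Z,6E)-9-[(2S)-6-(tert-butyldimethylsilyloxy)-2,7,8-trimethyl-4-oxochroman-2-yl]-6-methyl-2-(4-methylpent-3-en-1-yl)nona-2,6-dienoate | CC(C)=CCC/C(=C/CC/C(C)=C/CC[C@@]1(C)CC(=O)c2cc(O[Si](C)(C)C(C)(C)C)c(C)c(C)c2O1)C(=O)OC | intermediate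
21 | methyl (2Z,6E)-9-[(2S)-6-(tert-butyldimethylsilyloxy)-4-hydroxy-2,7,8-trimethylchroman-2-yl]-6-methyl-2-(4-methylpent-3-en-1-yl)nona-2,6-dienoate (C4 epimers) | CC(C)=CCC/C(=C/CC/C(C)=C/CC[C@@]1(C)CC(O)c2cc(O[Si](C)(C)C(C)(C)C)c(C)c(C)c2O1)C(=O)OC | intermediate
22 | methyl (2Z,6E)-9-[(2S)-6-(tert-butyldimethylsilyloxy)-2,7,8-trimethyl-2H-chromen-2-yl]-6-methyl-2-(4-methylpent-3-en-1-yl)nona-2,6-dienoate | CC(C)=CCC/C(=C/CC/C(C)=C/CC[C@@]1(C)C=Cc2cc(O[Si](C)(C)C(C)(C)C)c(C)c(C)c2O1)C(=O)OC | intermediate
23 | (2Z,6E)-9-[(2S)-6-hydroxy-2,7,8-trimethyl-2H-chromen-2-yl]-6-methyl-2-(4-methylpent-3-en-1-yl)nona-2,6-dienoic acid | CC(C)=CCC/C(=C/CC/C(C)=C/CC[C@@]1(C)C=Cc2cc(O)c(C)c(C)c2O1)C(=O)O | target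

**Summary**

Total step count: 14. Longest linear sequence: 10 steps (steps 4, 5, 7, 8, 9, 10, 11, 12, 13, 14, from geranyl acetate).

**Steps most likely to fail, with fallbacks**

Step 11 (proposed new method). The alkyl transfer from zirconium through copper to the hindered, oxygen-bearing C2 may be too slow, so that the cation is instead reduced or desilylated. The chiral alkylcopper may also discriminate the two faces of the cation poorly, or Zr–H may attack the ester before hydrozirconation is complete. The fallback uses known chemistry, sets out from enal 15 and chromone 5, and comes back at 20. Ohira–Bestmann homologation of 15 (dimethyl (1-diazo-2-oxopropyl)phosphonate, K2CO3, MeOH) should give methyl (2Z,6E)-6-methyl-2-(4-methylpent-3-en-1-yl)nona-2,6-dien-8-ynoate F1. Copper-catalysed enantioselective alkynylation of the chromone (CuI, chiral bis(oxazoline), TBSOTf, iPr2NEt, toluene, −78 °C; known for 2-alkylchromones and terminal alkynes, giving tetrasubstituted C2) should proceed through 4,6-bis(tert-butyldimethylsilyloxy)-2,7,8-trimethylchromenylium triflate F2 and the (2R)-2-alkynyl-4-silyloxy-2H-chromene F3. Aqueous HCl then gives the (2R)-2-alkynylchroman-4-one F4, which has the same spatial arrangement as (S)-20; the descriptor changes only because the alkynyl carbon outranks C3. Diimide (2-nitrobenzenesulfonylhydrazide, Et3N, CH2Cl2, rt) should then saturate the triple bond through the (8Z)-alkenyl chromanone F5, while the three trisubstituted alkenes react far more slowly, to give 20.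

Step 6. The alkylation may stall or go astray through a second alkylation of the product, loss of trifluoroethoxide from phosphorus, and E2 elimination of the unactivated homoallylic bromide. The fallback sets out from bromide 11 and comes back at phosphonate 12, and builds the fluorinated phosphonate after the C–C bond instead of before it. Alkylation of the robust trimethyl phosphonoacetate (NaH, DMF) with 11 should give methyl 2-(dimethoxyphosphoryl)-6-methylhept-5-enoate F6. Selective P–O-methyl cleavage with TMSBr gives methyl 2-[bis(trimethylsilyloxy)phosphoryl]-6-methylhept-5-enoate F7. Oxalyl chloride with catalytic DMF converts this to methyl 2-(dichlorophosphoryl)-6-methylhept-5-enoate F8, and 2,2,2-trifluoroethanol with Et3N then gives 12.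

Step 13. The benzylic sulfamate may ionise to a C4 cation that is captured by the nearby side-chain alkene (six-membered cation–olefin cyclisation) or by the carbamate nitrogen before the C3 proton is lost. The fallback sets out from ketone 20 and comes back at chromene 22 without any C4 cation. Enolisation and triflation (KN(SiMe3)2, PhNTf2, THF, −78 °C, kept cold to outrun β-elimination of the aryloxide) should give methyl (2Z,6E)-9-[(2S)-6-(tert-butyldimethylsilyloxy)-2,7,8-trimethyl-4-(trifluoromethylsulfonyloxy)-2H-chromen-2-yl]-6-methyl-2-(4-methylpent-3-en-1-yl)nona-2,6-dienoate F9. Reduction of the enol triflate with formate (Pd(OAc)2, PPh3, Bu3N, HCO2H, DMF, 60 °C; zerovalent palladium formed in the flask) then gives 22.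

**Further compounds**

F1 | step 11 | methyl (2Z,6E)-6-methyl-2-(4-methylpent-3-en-1-yl)nona-2,6-dien-8-ynoate | CC(C)=CCC/C(=C/CC/C(C)=C/C#C)C(=O)OC
F2 | step 11 | 4,6-bis(tert-butyldimethylsilyloxy)-2,7,8-trimethylchromenylium trifluoromethanesulfonate | Cc1cc(O[Si](C)(C)C(C)(C)C)c2cc(O[Si](C)(C)C(C)(C)C)c(C)c(C)c2[o+]1.[O-]S(=O)(=O)C(F)(F)F
F3 | step 11 | methyl (2Z,6E)-9-[(2R)-4,6-bis(tert-butyldimethylsilyloxy)-2,7,8-trimethyl-2H-chromen-2-yl]-6-methyl-2-(4-methylpent-3-en-1-yl)nona-2,6-dien-8-ynoate | CC(C)=CCC/C(=C/CC/C(C)=C/C#C[C@@]1(C)C=C(O[Si](C)(C)C(C)(C)C)c2cc(O[Si](C)(C)C(C)(C)C)c(C)c(C)c2O1)C(=O)OC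
F4 | step 11 | methyl (2Z,6E)-9-[(2R)-6-(tert-butyldimethylsilyloxy)-2,7,8-trimethyl-4-oxochroman-2-yl]-6-methyl-2-(4-methylpent-3-en-1-yl)nona-2,6-dien-8-ynoate | CC(C)=CCC/C(=C/CC/C(C)=C/C#C[C@@]1(C)CC(=O)c2cc(O[Si](C)(C)C(C)(C)C)c(C)c(C)c2O1)C(=O)OC
F5 | step 11 | methyl (2Z,6E,8Z)-9-[(2R)-6-(tert-butyldimethylsilyloxy)-2,7,8-trimethyl-4-oxochroman-2-yl]-6-methyl-2-(4-methylpent-3-en-1-yl)nona-2,6,8-trienoate | CC(C)=CCC/C(=C/CC/C(C)=C/C=C\[C@@]1(C)CC(=O)c2cc(O[Si](C)(C)C(C)(C)C)c(C)c(C)c2O1)C(=O)OC
F6 | step 6 | methyl 2-(dimethoxyphosphoryl)-6-methylhept-5-enoate | COC(=O)C(CCC=C(C)C)P(=O)(OC)OC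
F7 | step 6 | methyl 2-[bis(trimethylsilyloxy)phosphoryl]-6-methylhept-5-enoate | COC(=O)C(CCC=C(C)C)P(=O)(O[Si](C)(C)C)O[Si](C)(C)C
F8 | step 6 | methyl 2-(dichlorophosphoryl)-6-methylhept-5-enoate | COC(=O)C(CCC=C(C)C)P(=O)(Cl)Cl
F9 | step 13 | methyl (2Z,6E)-9-[(2S)-6-(tert-butyldimethylsilyloxy)-2,7,8-trimethyl-4-(trifluoromethylsulfonyloxy)-2H-chromen-2-yl]-6-methyl-2-(4-methylpent-3-en-1-yl)nona-2,6-dienoate | CC(C)=CCC/C(=C/CC/C(C)=C/CC[C@@]1(C)C=C(OS(=O)(=O)C(F)(F)F)c2cc(O[Si](C)(C)C(C)(C)C)c(C)c(C)c2O1)C(=O)OC
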